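Target has two roads.

    starting material + acid → weak acid + acid + target (k1 = 3200 L mol⁻¹ s⁻¹)
    weak acid ⇌ conjugate base + acid, settled at all times (K2 = 2.0 × 10⁻⁷ M)
    starting material → weak acid + target (k3 = 0.033 s⁻¹)
    starting material + weak acid ⇌ idle adduct, settled at all times (K4 = 29 L mol⁻¹)
    starting material + protic impurity → quenched substrate (k5 = 0.46 L mol⁻¹ s⁻¹)
    crystals ⇌ weak acid, rate k6*(cs6 - [weak acid]) while solid is left; crystals form when [weak acid] > cs6 (cs6 = 0.56 mM, k6 = 2.6 s⁻¹)
starting material 18 mM (fed, over 8.0 s); acid 0.0180 mM; protic impurity 18.0 mM; time 12 s
- acid is the free proton; pH is minus the decimal logarithm of its molar concentration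
- weak acid is meant together with its idle adduct and crystals
- solid, in amounts per volume of the solution: crystals
- run time (flask): 12 s
- part of the starting material that has reacted at 12 s
- pH of the solution at 12 s

Turn the question round: what would the numbers need for the unaided road to overtake the acid road? Take the tie as the zero of your scale. Starting material leaves by the acid road at 3200 L mol⁻¹ s⁻¹ times c(acid) and by the unaided road at 0.033 s⁻¹, so the two run equal at the break-even acid:

c* = 0.033 s⁻¹ / 3200 L mol⁻¹ s⁻¹ = 0.0103 mM

Your charge of acid stands at 1.75 times that. Weak acid adds to it. I take free weak acid at its solubility, 0.56 mM; c(acid) minus c(conjugate base) equals the charge, and their product is 2.0 × 10⁻⁷ M times 0.56 mM: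

c(acid) = 0.0229 mM, or 2.22 times c*

The acid road therefore runs ahead. Add the impurity loss, pseudo-first-order at 0.00828 s⁻¹, and the total is:

k = 0.115 s⁻¹

Feeding for 8.0 s at this k, then standing until 12 s, gives 58.6% reacted. The pH I commit to is that of the acid level above.

The forecast says 60% (57% to 63%) and pH 4.6 (4.56 to 4.64), on its own sum of the rates, which “gives a total of about 0.12” per second. Its figure for the part reacted is higher than mine.

The flask gives 60.9% reacted and pH 4.60, both inside the forecast's range.

In this flask the feed ran until 8.00 s; at that moment weak acid stood at 1.03 mM, above its solubility, and crystals at 4.53 mM. By 12.0 s, with the feed over, starting material stood at 39.1% and crystals at 8.98 mM, with acid at 0.0251 mM, still 2.44 times c*. The idle adduct then stood at 1.01% and made no difference to the part reacted.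

Now take the neighbour flask charged with 0.031 mM of acid. The same reckoning gives c(acid) = 0.0343 mM, which is 3.33 times c*, so k = 0.151 s⁻¹ and 68.3% reacted. That neighbour flask gives 69.6%.

All constants come from no measurement; no experiment stands behind them.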